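**Structural features**

Abyssinone D (10) is a 2'-hydroxychalcone: two benzene rings joined by a three-carbon (E)-propenone chain, with no further ring. Ring A is a 2,4-dihydroxyphenyl group whose C1' carries the carbonyl carbon. Ring B is a 1,3,4,5-tetrasubstituted benzene with the β-alkene carbon on C1, a methoxy group on C3, a free hydroxyl on C4 and a 3-methylbut-2-enyl (prenyl) group on C5. There is no stereocentre, so no stereocentres stand next to each other; the only stereochemical element is the E geometry of the Cα=Cβ bond. The fragile sites are the prenyl group ortho to the C4 phenol (acid closes it to a 2,2-dimethylchroman, metal hydrides can move its double bond), the C2' hydroxyl (under base or acid it adds to Cβ and closes the flavanone), the three oxidisable phenols and the enone. The skeleton is therefore simple; the real difficulty is to form the one strategic enone C–C bond and then unmask three phenols of different acidity without triggering either cyclisation, and, in the plan adopted here, to send an acyl group to the terminal carbon of an aryl acetylene. The key step uses the C2' hydroxyl of ring A, which lies ortho to C1' and so next to the carbonyl carbon: ring A plus the carbonyl carbon is a salicylaldehyde whose phenoxide oxygen can bind rhodium and hand it the formyl C–H, while Cα and Cβ come from an ethynyl group on C1 of ring B. Because this hydroxyl belongs to the target, the directing group costs no step to install or remove.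

**Logic of the disconnections**

10 to 9. The two O–Si bonds at O4' of ring A and O4 of ring B are cut last. The 4'-hydroxyl is more acidic than the chelated 2'-hydroxyl and would compete for base and rhodium, and the ring B phenol has to pass through palladium and methanolic carbonate, so both are carried as silyl ethers. The gain is that the last step is a single deprotection. The demand is that it runs close to neutral, so that neither the flavanone nor the chroman closes.

9 to 8 and 6. The bond between the carbonyl carbon and Cα is cut, so that the formyl C–H of 8 adds across the triple bond of 6. This divides the molecule into two halves of similar size, uses every atom of both, and leaves the 2'-hydroxyl unprotected because it is the directing group. The forward step must deliver the acyl group to the terminal alkyne carbon, add H and acyl syn (E-alkene), avoid decarbonylation and alkyne oligomerisation, and leave the silyl ethers and the prenyl alkene untouched.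

6 to 4 and 5. The triple bond is cut between the benzylic carbon and the terminal carbon, which is supplied by 5 in a one-carbon homologation of the aldehyde. The gain is that the alkyne comes from a formyl group already present in the cheapest ring B starting material. The demand is that the methanolic carbonate does not strip the aryl silyl ether, which is why a triisopropylsilyl group flanked by two ortho substituents is chosen.

4 to 2 and 3. The C5–CH2 bond between ring B and the prenyl group is cut as a cross-coupling of an aryl iodide with an allylic stannane. The gain is that the prenyl position is fixed by the position of the iodine, with no reliance on electrophilic substitution of a phenol. The demand is transfer of the allylic group through its primary carbon, without migration of the double bond.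

2 to 1. The O–Si bond is cut. Silylation comes before the coupling so that no free ortho-iodophenol meets palladium and no free ortho-prenylphenol is ever exposed. The demand is silylation of a phenol that sits between a methoxy group and iodine.

8 to 7. The O–Si bond at O4 is cut. The gain is a one-step entry from a commodity aldehyde. The demand is selectivity for the 4-hydroxyl over the hydrogen-bonded 2-hydroxyl.

**Other disconnections considered**

Alternative 1: The cut is the C5–CH2 bond of ring B, made at a late stage. The forward key step heats the aryl 1,1-dimethylallyl ether A1, a chalcone whose ring A hydroxyls are methoxymethyl ethers. A [3,3] aromatic Claisen rearrangement then moves the C5 unit from O4 to C5 with allylic inversion and gives the prenyl phenol A2.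
- In its favour: only one ortho position is free, because C3 carries the methoxy group, so the site of prenylation is unambiguous. The inversion converts the tertiary ether into the linear prenyl group, and the geminal methyl groups lower the temperature needed.
- Against it: the tertiary allyl aryl ether cannot be made by simple alkylation. It usually needs a propargyl ether and a semi-hydrogenation, which must precede the condensation because the chalcone alkene would not survive it. The ether easily ionises and loses its C5 unit on heating. The freed phenol next to the new prenyl group can cyclise to the chroman at the rearrangement temperature. The final removal of two methoxymethyl ethers needs acid, the very condition that closes the chroman and the flavanone.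
- Structure: A1 carries the complete chalcone through a thermal step, whereas the chosen plan joins two robust halves late.
- Mechanism: the pericyclic step has no regiochemical risk at the enone, because the enone comes from an aldol condensation. On this point the alternative is better than the chosen plan, whose weak point is the orientation of alkyne insertion. It also needs no tin, palladium or rhodium, which is a further point in its favour.
- Step economy: about seven steps against six. The two plans are equal in having no stereocentre to control.

Alternative 2: The cuts are the C1'–C2' and C5'–C6' bonds, so ring A is built rather than bought. The forward key step is a Diels–Alder reaction of 1-methoxy-1,3-bis(trimethylsilyloxy)buta-1,3-diene A4 with the ethynyl ketone of the cross-conjugated enynone A3. Aromatisation by 1,4-elimination of the methoxy group and hydrolysis of the trimethylsilyl ethers then give A5, the chalcone with only the ring B phenol silylated.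
- In its favour: the polarity match between the nucleophilic CH2 terminus of A4 and the β-carbon of the ynone places the oxygens at C2' and C4'. Both ring A hydroxyls emerge free without any protecting group. No transition metal is involved in the key step.
- Against it: ring A is a commodity resorcinol, so its construction is a detour. A3 has three electrophilic sites (ynone β-carbon, enone β-carbon, carbonyl) and is prone to polymerisation. A4 is a bis-silyl dienolate that often reacts stepwise and may stop at open-chain Michael adducts or close through oxygen. A3 needs about three steps from an aldehyde of the type of 4.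
- Structure: the alternative forms two bonds and a ring where the chosen plan forms one bond.
- Mechanism: the alternative is the equal of the chosen plan in ending with one fluoride deprotection. It is better in that the enone geometry is set by an early olefination and ring A needs no protection.
- Step economy: about eight steps against six, so it is clearly worse on step count and on chemoselectivity.

Alternative 3: The cut is the bond between Cβ and C1 of ring B. In the forward key step a hydroxo complex of monovalent rhodium, [Rh(OH)(cod)]2, transfers the aryl group of the boronate A7 to C2 of 7-(methoxymethoxy)chromone A6. The resulting flavanone A8 is opened in the same pot by hydroxide through E1cB loss of the ring A phenoxide, giving the E-chalcone A9.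
- In its favour: the aryl group can only go to C2, so the connectivity is secure. The C2' hydroxyl is latent in the pyranone oxygen and needs no protecting group.
- Against it: chromones are vinylogous esters and sluggish acceptors. The electron-rich A7 is exposed to protodeboronation at the temperatures needed. The flavanone–chalcone equilibrium may return towards A8 on neutralisation. Ring B has to be prepared as a boronate, which the formyl group of 1 does not offer directly. The methoxymethyl ethers of A9 again need a final acid treatment.
- Structure: both plans join ring B to a preformed ring A unit in one convergent step and are equal on that point.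
- Mechanism: both use rhodium and both exploit the C2' oxygen. The alternative is better in the certainty of its regiochemistry, and worse in its reliance on an equilibrium and on an acidic last step.
- Step economy: seven to eight steps against six.

Key step: step 5

Remark on the chemistry: primed locants refer to ring A and unprimed ones to ring B. In the key step the carbonate is used in catalytic amount and the alkyne is added slowly, to limit base-induced closure of the product and oligomerisation of the alkyne.

**Route**

Step 1
Reactants: 1 5-iodovanillin (4-hydroxy-3-iodo-5-methoxybenzaldehyde)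
Product: 2 3-iodo-5-methoxy-4-[(triisopropylsilyl)oxy]benzaldehyde
Conditions: TIPSCl, imidazole, DMAP (cat.), DMF, rt to 40 °C
Reagents that add atoms: triisopropylsilyl chloride, CC(C)[Si](Cl)(C(C)C)C(C)C
Why: Silylation of a phenol with an imidazole-activated silyl chloride; the para-formyl and ortho-iodo groups make the phenol acidic, so its phenoxide should attack silicon despite two ortho substituents. The bulky triisopropylsilyl group is chosen because it must later outlast methanolic carbonate.

Step 2
Reactants: 2 3-iodo-5-methoxy-4-[(triisopropylsilyl)oxy]benzaldehyde; 3 tributyl(3-methylbut-2-en-1-yl)stannane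
Product: 4 3-methoxy-5-(3-methylbut-2-en-1-yl)-4-[(triisopropylsilyl)oxy]benzaldehyde
Conditions: Pd(PPh3)4 (5 mol%), degassed DMF, 90 °C
Reagents that add atoms: none
Why: Migita–Kosugi–Stille coupling: oxidative addition of the aryl iodide to zerovalent palladium, transfer of the allylic group from tin and reductive elimination at the less substituted terminus of the η3-prenyl ligand should give the linear prenyl arene. Aldehyde, methyl ether and silyl ether are inert under these neutral conditions.

Step 3
Reactants: 4 3-methoxy-5-(3-methylbut-2-en-1-yl)-4-[(triisopropylsilyl)oxy]benzaldehyde; 5 dimethyl (1-diazo-2-oxopropyl)phosphonate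
Product: 6 [4-ethynyl-2-methoxy-6-(3-methylbut-2-en-1-yl)phenoxy]tri(propan-2-yl)silane
Conditions: K2CO3, MeOH–THF, 0 °C to rt
Reagents that add atoms: none
Why: Seyferth–Gilbert homologation in its Ohira–Bestmann form: methoxide deacylates 5 to the diazomethylphosphonate anion, which olefinates the aldehyde in Horner–Wadsworth–Emmons fashion, and loss of dimethyl phosphate and N2 with a 1,2-hydride shift gives the terminal alkyne. The silyl ether is shielded by three isopropyl groups and two ortho substituents and should outlast the mild base at low temperature.

Step 4
Reactants: 7 2,4-dihydroxybenzaldehyde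
Product: 8 4-[(tert-butyldimethylsilyl)oxy]-2-hydroxybenzaldehyde
Conditions: TBSCl (1.05 equiv), imidazole, CH2Cl2, 0 °C
Reagents that add atoms: tert-butyldimethylsilyl chloride, CC(C)(C)[Si](C)(C)Cl
Why: Regioselective phenol silylation: the 4-hydroxyl is the more acidic and the unhindered one, whereas the 2-hydroxyl is held in a hydrogen bond to the formyl oxygen, so one equivalent of silyl chloride at 0 °C should react at O4 only.

Step 5
Reactants: 8 4-[(tert-butyldimethylsilyl)oxy]-2-hydroxybenzaldehyde; 6 [4-ethynyl-2-methoxy-6-(3-methylbut-2-en-1-yl)phenoxy]tri(propan-2-yl)silane
Product: 9 (2E)-1-{4-[(tert-butyldimethylsilyl)oxy]-2-hydroxyphenyl}-3-{3-methoxy-5-(3-methylbut-2-en-1-yl)-4-[(triisopropylsilyl)oxy]phenyl}prop-2-en-1-one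
Conditions: [RhCl(cod)]2 (2.5 mol%), dppf = Fe(C5H4PPh2)2 (5 mol%), Na2CO3 (10 mol%), PhMe, 100 °C, 8 in slight excess, 6 added slowly
Reagents that add atoms: none
Why: Chelation-assisted intermolecular alkyne hydroacylation: carbonate forms the phenoxide of 8, which replaces chloride on the diphosphine-ligated monovalent rhodium, and the bound metal inserts into the neighbouring formyl C–H to give a five-membered acyl(hydrido) chelate of trivalent rhodium (Rh, O, C2', C1' and the acyl carbon) that is too rigid to decarbonylate easily. Alkyne 6 then inserts into Rh–H by syn addition with the metal on the terminal carbon and the hydride on the aryl-bearing carbon, C–C reductive elimination forms the bond between the carbonyl carbon and Cα and returns monovalent rhodium, and exchange with a further molecule of 8 releases 9. The closest known reaction type is the addition of salicylaldehydes to alkynes under [RhCl(cod)]2, a diphosphine and carbonate, which gives 2-alkenoylphenols. No ring is closed and no stereocentre is formed; the E geometry follows from the syn delivery of hydrogen and acyl across the triple bond. The selectivity needed is linear over branched: the wide-bite-angle ferrocenyl diphosphine crowds the metal so that it should prefer the unsubstituted alkyne terminus, and the 3,4,5-trisubstituted aryl group adds to that steric bias. Chemoselectivity rests on the trisubstituted prenyl alkene being a poor ligand and a poor insertion partner, on the silyl ethers being inert to rhodium, and on the carbonate being only catalytic, which also limits oxa-Michael closure of the product; slow addition of 6 keeps the alkyne concentration low and should suppress its oligomerisation.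

Step 6
Reactants: 9 (2E)-1-{4-[(tert-butyldimethylsilyl)oxy]-2-hydroxyphenyl}-3-{3-methoxy-5-(3-methylbut-2-en-1-yl)-4-[(triisopropylsilyl)oxy]phenyl}prop-2-en-1-one
Product: 10 abyssinone D, (2E)-1-(2,4-dihydroxyphenyl)-3-[4-hydroxy-3-methoxy-5-(3-methylbut-2-en-1-yl)phenyl]prop-2-en-1-one
Conditions: Bu4NF (2.5 equiv), AcOH (3 equiv), THF, 0 °C to rt
Reagents that add atoms: none
Why: Fluoride-induced cleavage of both aryl silyl ethers, driven by the Si–F bond and the phenoxide leaving groups. Acetic acid protonates the phenoxides as they form, which should prevent addition of the 2'-oxygen to the enone (flavanone) and avoids any acid strong enough to cyclise the ortho-prenylphenol to a chroman.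

**Compound list**

1 | 5-iodovanillin (4-hydroxy-3-iodo-5-methoxybenzaldehyde) | COc1cc(C=O)cc(I)c1O | starting material
2 | 3-iodo-5-methoxy-4-[(triisopropylsilyl)oxy]benzaldehyde | COc1cc(C=O)cc(I)c1O[Si](C(C)C)(C(C)C)C(C)C | intermediate
3 | tributyl(3-methylbut-2-en-1-yl)stannane | CCCC[Sn](CCCC)(CCCC)CC=C(C)C | starting material
4 | 3-methoxy-5-(3-methylbut-2-en-1-yl)-4-[(triisopropylsilyl)oxy]benzaldehyde | COc1cc(C=O)cc(CC=C(C)C)c1O[Si](C(C)C)(C(C)C)C(C)C | intermediate
5 | dimethyl (1-diazo-2-oxopropyl)phosphonate | COP(=O)(OC)C(=[N+]=[N-])C(C)=O | starting material
6 | [4-ethynyl-2-methoxy-6-(3-methylbut-2-en-1-yl)phenoxy]tri(propan-2-yl)silane | COc1cc(C#C)cc(CC=C(C)C)c1O[Si](C(C)C)(C(C)C)C(C)C | intermediate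
7 | 2,4-dihydroxybenzaldehyde | O=Cc1ccc(O)cc1O | starting material
8 | 4-[(tert-butyldimethylsilyl)oxy]-2-hydroxybenzaldehyde | CC(C)(C)[Si](C)(C)Oc1ccc(C=O)c(O)c1 | intermediate
9 | (2E)-1-{4-[(tert-butyldimethylsilyl)oxy]-2-hydroxyphenyl}-3-{3-methoxy-5-(3-methylbut-2-en-1-yl)-4-[(triisopropylsilyl)oxy]phenyl}prop-2-en-1-one | COc1cc(/C=C/C(=O)c2ccc(O[Si](C)(C)C(C)(C)C)cc2O)cc(CC=C(C)C)c1O[Si](C(C)C)(C(C)C)C(C)C | intermediate
10 | abyssinone D, (2E)-1-(2,4-dihydroxyphenyl)-3-[4-hydroxy-3-methoxy-5-(3-methylbut-2-en-1-yl)phenyl]prop-2-en-1-one | COc1cc(/C=C/C(=O)c2ccc(O)cc2O)cc(CC=C(C)C)c1O | target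

**Step count and risks**

Total step count: 6. Longest linear sequence: 5 steps (steps 1, 2, 3, 5 and 6, from 1 to 10); step 4 is the one-step side branch.

Step 5 (key step). The likeliest failures are:
- insertion of the alkyne in the opposite orientation, which would send the acyl group to the aryl-bearing carbon, because a terminal aryl alkyne has no strong electronic bias for the linear mode;
- oligomerisation of the terminal alkyne at monovalent rhodium;
- decarbonylation of the acyl hydride if chelation is lost;
- base-induced addition of the 2'-oxygen to the new enone;
- migration of the prenyl double bond by a rhodium hydride.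

The fallback sets out from 6 and 8 and returns at 10. Compound 8 is silylated at O2 as well (TBSCl, imidazole, DMAP, DMF, 40 °C) to 2,4-bis[(tert-butyldimethylsilyl)oxy]benzaldehyde F1. Hydrozirconation of 6 with Cp2Zr(H)Cl (CH2Cl2, rt) places the metal on the terminal carbon by sterically controlled syn addition and gives the (E)-alkenylzirconocene chloride F2. F2 is added to F1 with catalytic ZnBr2 in THF, and aqueous work-up should give the racemic allylic alcohol (2E)-1-{2,4-bis[(tert-butyldimethylsilyl)oxy]phenyl}-3-{3-methoxy-5-(3-methylbut-2-en-1-yl)-4-[(triisopropylsilyl)oxy]phenyl}prop-2-en-1-ol F3. MnO2 in CH2Cl2 oxidises this benzylic and allylic alcohol to the tris-silyl chalcone F4. The buffered fluoride of step 6, with one more equivalent, takes F4 to 10.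

Step 2. The prenyl group may be transferred through its tertiary carbon, giving the 1,1-dimethylallyl isomer. Transmetalation next to the bulky silyl ether may be slow enough for protodeiodination to compete, and the double bond may migrate towards the ring at 90 °C. The fallback sets out from 2 and returns at 4. A Stille coupling with tributyl(prop-2-en-1-yl)stannane (Pd(PPh3)4, PhMe, 90 °C) transfers the symmetrical allyl group and gives 3-methoxy-5-(prop-2-en-1-yl)-4-[(triisopropylsilyl)oxy]benzaldehyde F5. Cross-metathesis of F5 with excess 2-methylbut-2-ene (second-generation Grubbs catalyst, RuCl2(=CHPh)(H2IMes)(PCy3), CH2Cl2, 40 °C) then converts the allyl group into the prenyl group of 4.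

Step 3. Methoxide may cleave the aryl silyl ether before the aldehyde has reacted, because the phenoxide para to a formyl group is a good leaving group; the resulting phenoxide aldehyde would resist homologation. The fallback sets out from 4 and returns at 6, and is aprotic throughout (Corey–Fuchs sequence). CBr4 and PPh3 in CH2Cl2 at 0 °C give the dibromoalkene {4-(2,2-dibromoethenyl)-2-methoxy-6-(3-methylbut-2-en-1-yl)phenoxy}tri(propan-2-yl)silane F6. n-BuLi (2.1 equiv, THF, −78 °C) converts F6 by bromine–lithium exchange and rearrangement into the lithium acetylide F7, which is protonated to 6 on aqueous work-up.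

**Further compounds**

F1 | step 5 | 2,4-bis[(tert-butyldimethylsilyl)oxy]benzaldehyde | CC(C)(C)[Si](C)(C)Oc1ccc(C=O)c(O[Si](C)(C)C(C)(C)C)c1
F2 | step 5 | chloridobis(cyclopentadienyl){(E)-2-[3-methoxy-5-(3-methylbut-2-en-1-yl)-4-(triisopropylsilyloxy)phenyl]ethenyl}zirconium | Cl[Zr](/C=C/c1cc(OC)c(O[Si](C(C)C)(C(C)C)C(C)C)c(CC=C(C)C)c1)(C1C=CC=C1)C1C=CC=C1
F3 | step 5 | (2E)-1-{2,4-bis[(tert-butyldimethylsilyl)oxy]phenyl}-3-{3-methoxy-5-(3-methylbut-2-en-1-yl)-4-[(triisopropylsilyl)oxy]phenyl}prop-2-en-1-ol (racemic) | COc1cc(/C=C/C(O)c2ccc(O[Si](C)(C)C(C)(C)C)cc2O[Si](C)(C)C(C)(C)C)cc(CC=C(C)C)c1O[Si](C(C)C)(C(C)C)C(C)C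
F4 | step 5 | (2E)-1-{2,4-bis[(tert-butyldimethylsilyl)oxy]phenyl}-3-{3-methoxy-5-(3-methylbut-2-en-1-yl)-4-[(triisopropylsilyl)oxy]phenyl}prop-2-en-1-one | COc1cc(/C=C/C(=O)c2ccc(O[Si](C)(C)C(C)(C)C)cc2O[Si](C)(C)C(C)(C)C)cc(CC=C(C)C)c1O[Si](C(C)C)(C(C)C)C(C)C
F5 | step 2 | 3-methoxy-5-(prop-2-en-1-yl)-4-[(triisopropylsilyl)oxy]benzaldehyde | COc1cc(C=O)cc(CC=C)c1O[Si](C(C)C)(C(C)C)C(C)C
F6 | step 3 | {4-(2,2-dibromoethenyl)-2-methoxy-6-(3-methylbut-2-en-1-yl)phenoxy}tri(propan-2-yl)silane | COc1cc(C=C(Br)Br)cc(CC=C(C)C)c1O[Si](C(C)C)(C(C)C)C(C)C
F7 | step 3 | lithium {[3-methoxy-5-(3-methylbut-2-en-1-yl)-4-(triisopropylsilyloxy)phenyl]ethynide} | [Li]C#Cc1cc(OC)c(O[Si](C(C)C)(C(C)C)C(C)C)c(CC=C(C)C)c1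
A1 | alternative 1 | (2E)-1-[2,4-bis(methoxymethoxy)phenyl]-3-{3-methoxy-4-[(2-methylbut-3-en-2-yl)oxy]phenyl}prop-2-en-1-one | COCOc1ccc(C(=O)/C=C/c2ccc(OC(C)(C)C=C)c(OC)c2)c(OCOC)c1
A2 | alternative 1 | (2E)-1-[2,4-bis(methoxymethoxy)phenyl]-3-[4-hydroxy-3-methoxy-5-(3-methylbut-2-en-1-yl)phenyl]prop-2-en-1-one | COCOc1ccc(C(=O)/C=C/c2cc(OC)c(O)c(CC=C(C)C)c2)c(OCOC)c1
A3 | alternative 2 | (1E)-1-[4-(tert-butyldimethylsilyloxy)-3-methoxy-5-(3-methylbut-2-en-1-yl)phenyl]pent-1-en-4-yn-3-one | C#CC(=O)/C=C/c1cc(OC)c(O[Si](C)(C)C(C)(C)C)c(CC=C(C)C)c1
A4 | alternative 2 | 1-methoxy-1,3-bis(trimethylsilyloxy)buta-1,3-diene | COC(O[Si](C)(C)C)=CC(=C)O[Si](C)(C)C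
A5 | alternative 2 | (2E)-3-[4-(tert-butyldimethylsilyloxy)-3-methoxy-5-(3-methylbut-2-en-1-yl)phenyl]-1-(2,4-dihydroxyphenyl)prop-2-en-1-one | COc1cc(/C=C/C(=O)c2ccc(O)cc2O)cc(CC=C(C)C)c1O[Si](C)(C)C(C)(C)C
A6 | alternative 3 | 7-(methoxymethoxy)-4H-chromen-4-one | COCOc1ccc2c(=O)ccoc2c1
A7 | alternative 3 | 2-[3-methoxy-4-(methoxymethoxy)-5-(3-methylbut-2-en-1-yl)phenyl]-4,4,5,5-tetramethyl-1,3,2-dioxaborolane | COCOc1c(OC)cc(B2OC(C)(C)C(C)(C)O2)cc1CC=C(C)C
A8 | alternative 3 | 2-[3-methoxy-4-(methoxymethoxy)-5-(3-methylbut-2-en-1-yl)phenyl]-7-(methoxymethoxy)-2,3-dihydro-4H-chromen-4-one (racemic) | COCOc1ccc2c(c1)OC(CC2=O)c1cc(OC)c(OCOC)c(CC=C(C)C)c1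
A9 | alternative 3 | (2E)-1-[2-hydroxy-4-(methoxymethoxy)phenyl]-3-[3-methoxy-4-(methoxymethoxy)-5-(3-methylbut-2-en-1-yl)phenyl]prop-2-en-1-one | COCOc1ccc(C(=O)/C=C/c2cc(OC)c(OCOC)c(CC=C(C)C)c2)c(O)c1
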